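The quinone ring is numbered so that C1 and C4 are the carbonyl carbons, C2 bears OH, C3 the henicosyl chain, C5 OMe and C6 H. The oxygens on C1 and C5 flank C6 in a 1,3-relationship. This is the signature of a donor butadiene C1–C6–C5–C4, while C2–C3 with the chain maps onto an alk-2-ynoate. One thermal Diels–Alder reaction of 1,3-dimethoxy-1-(trimethylsilyloxy)butadiene 9 with methyl tetracos-2-ynoate 6 should form C3–C4 and C1–C2. The adduct aromatises by methanol loss and gives salicylate 12, with phenol and methyl ether already distinguished. The activating ester is then excised, and the oxygens at C4 and C2 are added by two regiocontrolled oxidations.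

Key step: step 5

Remarks on the chemistry:
- Ring atoms C1–C6 always refer to the numbering of the target quinone given above.
- C1 of docosan-1-ol ends as ring carbon C3, so the C22 alcohol supplies exactly the C21 side chain. The homologation reagent supplies ring carbon C2.
- Assumption: diene 9 is used as the mixture of C1=C2 geometric isomers, because this geometry disappears on aromatisation.

Step 1
Reactants: 1 docosan-1-ol
Product: 2 docosanal
Conditions: IBX (1.5 equiv), EtOAc, 80 °C; filter warm
Reagents that add atoms: none
Why: IBX oxidation of a primary alcohol stops at the aldehyde, and hot EtOAc keeps the waxy substrate dissolved while the spent iodine reagent stays insoluble and is filtered off.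

Step 2
Reactants: 2 docosanal
Product: 3 tricos-1-yne
Conditions: dimethyl (1-diazo-2-oxopropyl)phosphonate (1.3 equiv), K2CO3 (2 equiv), MeOH–THF, 23–35 °C
Reagents that add atoms: dimethyl (1-diazo-2-oxopropyl)phosphonate, CC(=O)C(=[N+]=[N-])P(=O)(OC)OC
Why: In the Ohira–Bestmann modification of the Seyferth–Gilbert homologation, methanolysis unmasks the diazomethylphosphonate anion, which olefinates the aldehyde, and N2 loss with a 1,2-hydride shift gives the terminal alkyne under base mild enough for an enolisable aliphatic aldehyde.

Step 3
Reactants: 3 tricos-1-yne; 4 methyl chloroformate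
Product: 6 methyl tetracos-2-ynoate, via lithium tricos-1-yn-1-ide 5 (not isolated)
Conditions: n-BuLi (1.05 equiv), THF, 0 °C; then ClCO2Me (1.5 equiv), −20 °C to 23 °C
Reagents that add atoms: none
Why: Acetylide acylation by irreversible deprotonation of the terminal alkyne and addition–elimination on the chloroformate is the standard entry to alk-2-ynoates, because the product ester is far less electrophilic than the excess chloroformate.

Step 4
Reactants: 7 methyl (E)-3-methoxybut-2-enoate
Product: 9 1,3-dimethoxy-1-(trimethylsilyloxy)buta-1,3-diene (mixture of C1=C2 geometric isomers), via lithium dienolate 8 (not isolated)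
Conditions: LiN(iPr)2 (1.1 equiv, commercial solution), THF, −78 °C; Me3SiCl (1.3 equiv), −78 °C to 23 °C; pentane, filtration under argon, vacuum distillation
Reagents that add atoms: chlorotrimethylsilane, C[Si](C)(C)Cl
Why: Kinetic γ-deprotonation of the β-methoxy enoate gives the extended (vinylogous) enolate, and the oxophilic silyl chloride traps it on oxygen (silyl ketene acetal formation), which is the established preparation of this diene.

Step 5
Reactants: 6 methyl tetracos-2-ynoate; 9 1,3-dimethoxy-1-(trimethylsilyloxy)buta-1,3-diene
Product: 12 methyl 2-henicosyl-6-hydroxy-4-methoxybenzoate, via cyclohexadiene cycloadduct 10 (not isolated), via aryl trimethylsilyl ether 11 (not isolated)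
Conditions: 9 (3 equiv, added in portions), neat melt, sealed tube, argon, 150 °C; then 1 M HCl, THF–MeOH, 23 °C
Reagents that add atoms: none
Why: This is a normal-electron-demand Diels–Alder reaction in which the unsubstituted CH2 terminus of the doubly donor-substituted diene (largest HOMO coefficient) attacks the electrophilic β-carbon of the ynoate (C3–C4 bond) slightly ahead of bonding between the ketene acetal carbon and the α-carbon (C1–C2 bond). The closest known reaction type is the thermal cycloaddition of 1-silyloxy-1,3-dialkoxybutadienes to alk-2-ynoates, which furnishes 4-alkoxy-6-alkylsalicylates. The single new ring, the six-membered carbocycle, is closed intermolecularly in a concerted, asynchronous, suprafacial–suprafacial [4+2] mode. Cyclohexa-1,4-diene 10 holds a mixed ketal across the ring from a doubly allylic CH2, so 1,4-elimination of methanol to arene 11 is driven by aromatisation, the acidic work-up cleaves the aryl silyl ether, and the one transient stereocentre of 10 vanishes, so no stereocontrol is required. Only regioselectivity is needed, and it is secured by the matched polarisation of the partners (both diene oxygens reinforce the nucleophilicity of the CH2 terminus and the ester polarises the alkyne), which puts the chain meta to both oxygens and the ester between chain and phenol. Excess diene is used because the released methanol protodesilylates part of it.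

Step 6
Reactants: 12 methyl 2-henicosyl-6-hydroxy-4-methoxybenzoate
Product: 14 3-henicosyl-5-methoxyphenol, via 2-henicosyl-6-hydroxy-4-methoxybenzoic acid 13 (not isolated)
Conditions: KOH (10 equiv), ethylene glycol–H2O, 140 °C; then conc. HCl to pH 1, same flask, 120 °C until gas evolution ends
Reagents that add atoms: none
Why: Forcing saponification overcomes the double ortho hindrance, and the liberated acid undergoes easy protodecarboxylation because ipso protonation at the carboxyl-bearing carbon C2 is ortho to the C1 hydroxyl and para to the C5 methoxy donor.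

Step 7
Reactants: 14 3-henicosyl-5-methoxyphenol
Product: 15 2-henicosyl-6-methoxycyclohexa-2,5-diene-1,4-dione
Conditions: (KSO3)2NO (2.5 equiv), n-Bu4NHSO4 (cat.), aq. KH2PO4 buffer, CH2Cl2–H2O, 23 °C
Reagents that add atoms: potassium nitrosodisulfonate (KSO3)2NO, [K+].[K+].[O]N(S(=O)(=O)[O-])S(=O)(=O)[O-]
Why: In the Teuber oxidation one nitrosodisulfonate radical abstracts the phenolic hydrogen, a second couples at the free para carbon C4, and loss of imidodisulfonate gives the p-quinone, while the phase-transfer salt carries the oxidant to the lipophilic substrate.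

Step 8
Reactants: 15 2-henicosyl-6-methoxycyclohexa-2,5-diene-1,4-dione
Product: 16 3-henicosyl-5-methoxybenzene-1,2,4-triyl triacetate
Conditions: Ac2O, H2SO4 (cat.), 25–40 °C; ice-water
Reagents that add atoms: acetic anhydride, CC(=O)OC(C)=O
Why: In the Thiele–Winter acetoxylation the C5 methoxy group feeds electron density through C6 into the C1 carbonyl, so the C4(=O)–C3=C2 enone stays the electrophilic half and acetate adds at C2, across the ring from the methoxy-bearing carbon as is the rule for donor-substituted quinones, before enolisation and peracetylation.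

Step 9
Reactants: 16 3-henicosyl-5-methoxybenzene-1,2,4-triyl triacetate
Product: 18 3-henicosyl-2-hydroxy-5-methoxycyclohexa-2,5-diene-1,4-dione (target), via 3-henicosyl-5-methoxybenzene-1,2,4-triol 17 (not isolated)
Conditions: K2CO3 (4 equiv), MeOH–THF, open to air, 23 °C; then 1 M HCl
Reagents that add atoms: none
Why: Base-mediated transesterification (Zemplén-type deacetylation) frees the triol, whose electron-rich anion autoxidises in air to the hydroxyquinone salt, and methanol as solvent makes any methoxide exchange at C5 degenerate, so the methyl ether is kept.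

Compound list
1 | docosan-1-ol | CCCCCCCCCCCCCCCCCCCCCCO | starting material
2 | docosanal | CCCCCCCCCCCCCCCCCCCCCC=O | intermediate
3 | tricos-1-yne | CCCCCCCCCCCCCCCCCCCCCC#C | intermediate
4 | methyl chloroformate | COC(=O)Cl | starting material
5 | lithium tricos-1-yn-1-ide | CCCCCCCCCCCCCCCCCCCCCC#C[Li] | intermediate
6 | methyl tetracos-2-ynoate | CCCCCCCCCCCCCCCCCCCCCC#CC(=O)OC | intermediate
7 | methyl (E)-3-methoxybut-2-enoate | CO/C(C)=C/C(=O)OC | starting material
8 | lithium 1,3-dimethoxybuta-1,3-dien-1-olate | COC(=C)C=C(OC)O[Li] | intermediate
9 | 1,3-dimethoxy-1-(trimethylsilyloxy)buta-1,3-diene (mixture of C1=C2 geometric isomers) | COC(=C)C=C(OC)O[Si](C)(C)C | intermediate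
10 | methyl 2-henicosyl-4,6-dimethoxy-6-(trimethylsilyloxy)cyclohexa-1,4-diene-1-carboxylate (racemic) | CCCCCCCCCCCCCCCCCCCCCC1=C(C(=O)OC)C(OC)(O[Si](C)(C)C)C=C(OC)C1 | intermediate
11 | methyl 2-henicosyl-4-methoxy-6-(trimethylsilyloxy)benzoate | CCCCCCCCCCCCCCCCCCCCCc1cc(OC)cc(O[Si](C)(C)C)c1C(=O)OC | intermediate
12 | methyl 2-henicosyl-6-hydroxy-4-methoxybenzoate | CCCCCCCCCCCCCCCCCCCCCc1cc(OC)cc(O)c1C(=O)OC | intermediate
13 | 2-henicosyl-6-hydroxy-4-methoxybenzoic acid | CCCCCCCCCCCCCCCCCCCCCc1cc(OC)cc(O)c1C(=O)O | intermediate
14 | 3-henicosyl-5-methoxyphenol | CCCCCCCCCCCCCCCCCCCCCc1cc(O)cc(OC)c1 | intermediate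
15 | 2-henicosyl-6-methoxycyclohexa-2,5-diene-1,4-dione | CCCCCCCCCCCCCCCCCCCCCC1=CC(=O)C=C(OC)C1=O | intermediate
16 | 3-henicosyl-5-methoxybenzene-1,2,4-triyl triacetate | CCCCCCCCCCCCCCCCCCCCCc1c(OC(C)=O)c(OC(C)=O)cc(OC)c1OC(C)=O | intermediate
17 | 3-henicosyl-5-methoxybenzene-1,2,4-triol | CCCCCCCCCCCCCCCCCCCCCc1c(O)c(O)cc(OC)c1O | intermediate
18 | 3-henicosyl-2-hydroxy-5-methoxycyclohexa-2,5-diene-1,4-dione | CCCCCCCCCCCCCCCCCCCCCC1=C(O)C(=O)C=C(OC)C1=O | target

Total step count: 9. Longest linear sequence: 8 steps (1 to 18 through steps 1, 2, 3, 5, 6, 7, 8 and 9).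

Steps most likely to fail

**1. Step 5.** The β-alkyl ynoate is only a moderate dienophile. Thermal decay or protodesilylation of the diene may outrun the cycloaddition, and elimination of silanol in place of methanol would blur the phenol/ether differentiation.

The fallback replaces the cycloaddition by an anionic ring construction. It sets out from docosanal 2.
- Wittig olefination with Ph3P=CHC(O)CH3 in toluene should give (E)-pentacos-3-en-2-one F1.
- NaOMe-mediated Michael addition of dimethyl malonate in MeOH–THF should give dimethyl 2-(2-oxopentacosan-4-yl)propanedioate F2.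
- This should close in the same flask by Dieckmann-type condensation to methyl 6-henicosyl-2-hydroxy-4-oxocyclohex-2-ene-1-carboxylate F3.
- Dehydrogenative aromatisation with Br2 in DMF (0 to 80 °C) should give methyl 2-henicosyl-4,6-dihydroxybenzoate F4.
- Mono-O-methylation with MeI and K2CO3 in acetone is selective for the hydroxyl that is not hydrogen-bonded to the ester. It comes back to the route at salicylate 12.

**2. Step 8.** The chain shields C2, so acetate may add partly at C6 (poor regioselectivity), and the strong acid may erode the methyl ether.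

The fallback oxygenates C2 by epoxidation instead of conjugate acetoxylation. It sets out from quinone 15.
- Weitz–Scheffer epoxidation with H2O2 and Na2CO3 in THF–MeOH should attack the more electrophilic C2=C3 bond, because C5=C6 is deactivated as a vinylogous ester. This should give 1-henicosyl-3-methoxy-7-oxabicyclo[4.1.0]hept-3-ene-2,5-dione F5.
- Acid-promoted opening at C3 with loss of the C2 hydrogen (cat. H2SO4 in CH2Cl2, as known for 2-alkylnaphthoquinone oxides) isomerises it directly to target 18, bypassing 16 and 17.

**3. Step 7.** Slow mass transfer between the aqueous radical oxidant and the waxy phenol may allow decay of the oxidant, incomplete conversion or ortho oxidation.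

The fallback is a homogeneous two-electron oxidation through a quinone monoketal. It sets out from phenol 14.
- PhI(OAc)2 (2.2 equiv) in MeOH–CH2Cl2 should first place methanol at C4, giving 3-henicosyl-4,5-dimethoxyphenol F6.
- Further oxidation in the same flask should give 3-henicosyl-4,4,5-trimethoxycyclohexa-2,5-dien-1-one F7.
- Mild ketal hydrolysis (1 M HCl, THF) comes back to the route at quinone 15.

Further compounds
F1 | step 5 | (E)-pentacos-3-en-2-one | CCCCCCCCCCCCCCCCCCCCC/C=C/C(C)=O
F2 | step 5 | dimethyl 2-(2-oxopentacosan-4-yl)propanedioate (racemic) | CCCCCCCCCCCCCCCCCCCCCC(CC(C)=O)C(C(=O)OC)C(=O)OC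
F3 | step 5 | methyl 6-henicosyl-2-hydroxy-4-oxocyclohex-2-ene-1-carboxylate (racemic, both stereocentres erased on aromatisation) | CCCCCCCCCCCCCCCCCCCCCC1CC(=O)C=C(O)C1C(=O)OC
F4 | step 5 | methyl 2-henicosyl-4,6-dihydroxybenzoate | CCCCCCCCCCCCCCCCCCCCCc1cc(O)cc(O)c1C(=O)OC
F5 | step 8 | 1-henicosyl-3-methoxy-7-oxabicyclo[4.1.0]hept-3-ene-2,5-dione (racemic, cis-fused epoxide) | CCCCCCCCCCCCCCCCCCCCCC12OC1C(=O)C=C(OC)C2=O
F6 | step 7 | 3-henicosyl-4,5-dimethoxyphenol | CCCCCCCCCCCCCCCCCCCCCc1cc(O)cc(OC)c1OC
F7 | step 7 | 3-henicosyl-4,4,5-trimethoxycyclohexa-2,5-dien-1-one | CCCCCCCCCCCCCCCCCCCCCC1=CC(=O)C=C(OC)C1(OC)OC
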